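## Retrosynthetic overview

1. Target ⇐ (R)-3-furyl carbinol carrying the complete E-enal/polyene chain. The succinic anhydride is made last along the presumed biogenetic path furan → singlet-oxygen endoperoxide → γ-hydroxybutenolide (secomanoalide type) → anhydride, run as one cascade.
2. Furyl carbinol ⇐ furan-3-carbaldehyde + silyl dienol ether of 2-homofarnesylbut-2-enal, by a catalytic asymmetric vinylogous Mukaiyama aldol that sets the (R)-carbinol and the E-enal.
3. Enal ⇐ pyruvaldehyde dimethyl acetal + (2E,6E)-farnesyl bromide (enolate alkylation), then ethylidene Wittig and acetal hydrolysis.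
4. Ring order: the furan is bought; the only ring made is the oxolane-2,5-dione, in the last step (bicyclic endoperoxide → butenolide → anhydride). The ring stereocentre is set there by OH-directed ketonisation.

Assumption 1: the presumed biogenesis is photooxygenation of a 3-alkylfuran to the 5-hydroxybutenolide, followed by redox-neutral tautomerisation to the anhydride (furan + O2 and the anhydride are isomers).

Assumption 2: the (S)-tryptophan-derived oxazaborolidinone directs the dienol ether to the Re face of furan-3-carbaldehyde, giving the (R)-carbinol. If the opposite sense is found, the (R)-tryptophan-derived catalyst is used with nothing else changed.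

## Route

Step 1
Reactants: 1 1,1-dimethoxypropan-2-one (pyruvaldehyde dimethyl acetal, 1.3 equiv); 2 (2E,6E)-farnesyl bromide
Product: 4 (5E,9E)-1,1-dimethoxy-6,10,14-trimethylpentadeca-5,9,13-trien-2-one, via lithium enolate 3 (not isolated)
Conditions: LiN(iPr)2 (1.3 equiv), THF, −78 °C, 45 min; then 2, −78 → −20 °C
Reagents that add atoms: none
Why: Kinetic deprotonation takes place at the methyl group (the acetal C–H is hindered and poorly acidic) and the lithium enolate is alkylated by the primary allylic bromide in an SN2 enolate alkylation that leaves the E,E geometry untouched; no stereocentre is formed.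

Step 2
Reactants: 4 (5E,9E)-1,1-dimethoxy-6,10,14-trimethylpentadeca-5,9,13-trien-2-one
Product: 6 (2E)-2-[(3E,7E)-4,8,12-trimethyltrideca-3,7,11-trien-1-yl]but-2-enal, via dimethyl acetal 5 (not isolated)
Conditions: EtPPh3Br, KN(SiMe3)2, THF, 0 °C; 4, −78 °C → rt; then 5% aq. oxalic acid, THF, rt
Reagents that add atoms: ethyltriphenylphosphonium bromide, CC[P+](c1ccccc1)(c1ccccc1)c1ccccc1.[Br-]; water, O
Why: Wittig olefination of the α,α-dialkoxy ketone with the non-stabilised ethylidene ylide, followed by mild acid hydrolysis of the allylic acetal, gives the enal; its double-bond geometry (drawn E, the stable form) is erased in step 3 and no stereocentre is formed.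

Step 3
Reactants: 6 (2E)-2-[(3E,7E)-4,8,12-trimethyltrideca-3,7,11-trien-1-yl]but-2-enal
Product: 7 (1E)-1-(tert-butyldimethylsilyloxy)-2-[(3E,7E)-4,8,12-trimethyltrideca-3,7,11-trien-1-yl]buta-1,3-diene
Conditions: tBuMe2SiOTf (1.2 equiv), Et3N (2 equiv), Et2O, 0 °C → rt
Reagents that add atoms: tert-butyldimethylsilyl trifluoromethanesulfonate, CC(C)(C)[Si](C)(C)OS(=O)(=O)C(F)(F)F
Why: Soft enolisation (O-silylation of the enal, then γ-deprotonation by the amine) gives the linear silyl dienol ether, mainly 1E from the s-trans enal; no stereocentre is formed.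

Step 4
Reactants: 7 (1E)-1-(tert-butyldimethylsilyloxy)-2-[(3E,7E)-4,8,12-trimethyltrideca-3,7,11-trien-1-yl]buta-1,3-diene; 8 furan-3-carbaldehyde (1.5 equiv)
Product: 9 (2E,5R)-5-(furan-3-yl)-5-hydroxy-2-[(3E,7E)-4,8,12-trimethyltrideca-3,7,11-trien-1-yl]pent-2-enal
Conditions: (4S)-4-(1H-indol-3-ylmethyl)-3-(4-methylphenylsulfonyl)-2-phenyl-1,3,2-oxazaborolidin-5-one (50 mol %, preformed from N-tosyl-L-tryptophan and PhBCl2), iPrOH (1.2 equiv), EtCN, −78 °C; aq. NaHCO3
Reagents that add atoms: none
Why: Catalytic asymmetric vinylogous Mukaiyama aldol reaction in which the boron Lewis acid binds the aldehyde, the indole shields its Si face, the γ-carbon of the α-substituted dienol ether attacks the Re face to set the (R)-carbinol, iPrOH takes up the silyl group, and the enal is re-formed as the stable E isomer.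

Step 5
Reactants: 9 (2E,5R)-5-(furan-3-yl)-5-hydroxy-2-[(3E,7E)-4,8,12-trimethyltrideca-3,7,11-trien-1-yl]pent-2-enal
Product: 13 target, via furan endoperoxide 10 (not isolated), via hydroxybutenolide 11 (not isolated), via furan-2,5-diol 12 (not isolated)
Conditions: O2 (1 atm), hν (white LED, >500 nm), 5,10,15,20-tetraphenylporphyrin (1 mol %), CH2Cl2 (5 mM), −78 °C, stopped at full consumption of 9; Ar sparge; 1,8-diazabicyclo[5.4.0]undec-7-ene (0.2 equiv), −78 → −30 °C; cold filtration through a short silica pad, concentration below 0 °C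
Reagents that add atoms: dioxygen, O=O
Why: Proposed new method: the 3-alkylfuran adds singlet oxygen in a [4+2] cycloaddition faster than the trisubstituted alkenes undergo the ene reaction, the amidine opens endoperoxide 10 by Kornblum–DeLaMare fragmentation to lactol 11 (either regioisomer would converge), and because the base is substoichiometric most of 11 stays ring-closed so that the amidinium/carboxylate pair can shuttle its acetal hydrogen to carbon (γ-deprotonation to the aromatic 2,5-dioxyfuran 12, then C-protonation at the two ring CH positions), an isomerisation that is estimated to be about 15–20 kcal/mol downhill and ends in the anhydride, with the ring stereocentre set in the last ketonisation, where the enol oxygen is hydrogen-bonded to the (R)-carbinol OH and the proton enters anti to the side chain (chelate-type model as in Fráter–Seebach chemistry, giving the syn 3S isomer) at a temperature too low for epimerisation; the closest known reaction types are the amine-mediated Kornblum–DeLaMare and γ-hydroxyenone-to-1,4-dicarbonyl isomerisation of 1,2-dioxines, amine-catalysed butenolide isomerisation through 2-oxyfuran dienolates, and the base-induced isomerisation of the parent 5-hydroxyfuran-2(5H)-one to the succinic anhydride level.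

## Compound list

1 | 1,1-dimethoxypropan-2-one (pyruvaldehyde dimethyl acetal) | COC(OC)C(C)=O | starting material
2 | (2E,6E)-farnesyl bromide, (2E,6E)-1-bromo-3,7,11-trimethyldodeca-2,6,10-triene | CC(C)=CCC/C(C)=C/CC/C(C)=C/CBr | starting material
3 | lithium enolate of 1 (lithium 3,3-dimethoxyprop-1-en-2-olate) | C=C(O[Li])C(OC)OC | intermediate (not isolated)
4 | (5E,9E)-1,1-dimethoxy-6,10,14-trimethylpentadeca-5,9,13-trien-2-one | COC(OC)C(=O)CC/C=C(\C)CC/C=C(\C)CCC=C(C)C | intermediate
5 | (2Z,6E,10E)-3-(dimethoxymethyl)-7,11,15-trimethylhexadeca-2,6,10,14-tetraene (acetal cis to the new methyl) | COC(OC)/C(CC/C=C(\C)CC/C=C(\C)CCC=C(C)C)=C\C | intermediate (not isolated)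
6 | (2E)-2-[(3E,7E)-4,8,12-trimethyltrideca-3,7,11-trien-1-yl]but-2-enal | CC(C)=CCC/C(C)=C/CC/C(C)=C/CC/C(C=O)=C\C | intermediate
7 | (1E)-1-(tert-butyldimethylsilyloxy)-2-[(3E,7E)-4,8,12-trimethyltrideca-3,7,11-trien-1-yl]buta-1,3-diene | C=C/C(CC/C=C(\C)CC/C=C(\C)CCC=C(C)C)=C/O[Si](C)(C)C(C)(C)C | intermediate
8 | furan-3-carbaldehyde | O=Cc1ccoc1 | starting material
9 | (2E,5R)-5-(furan-3-yl)-5-hydroxy-2-[(3E,7E)-4,8,12-trimethyltrideca-3,7,11-trien-1-yl]pent-2-enal | CC(C)=CCC/C(C)=C/CC/C(C)=C/CC/C(C=O)=C\C[C@@H](O)c1ccoc1 | intermediate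
10 | (2E,5R)-5-hydroxy-5-(2,3,7-trioxabicyclo[2.2.1]hept-5-en-5-yl)-2-[(3E,7E)-4,8,12-trimethyltrideca-3,7,11-trien-1-yl]pent-2-enal (both bridgehead epimers) | CC(C)=CCC/C(C)=C/CC/C(C)=C/CC/C(C=O)=C\C[C@@H](O)C1=CC2OOC1O2 | intermediate (not isolated)
11 | (2E,5R)-5-hydroxy-5-(2-hydroxy-5-oxo-2,5-dihydrofuran-3-yl)-2-[(3E,7E)-4,8,12-trimethyltrideca-3,7,11-trien-1-yl]pent-2-enal (lactol epimers) | CC(C)=CCC/C(C)=C/CC/C(C)=C/CC/C(C=O)=C\C[C@@H](O)C1=CC(=O)OC1O | intermediate (not isolated)
12 | (2E,5R)-5-(2,5-dihydroxyfuran-3-yl)-5-hydroxy-2-[(3E,7E)-4,8,12-trimethyltrideca-3,7,11-trien-1-yl]pent-2-enal | CC(C)=CCC/C(C)=C/CC/C(C)=C/CC/C(C=O)=C\C[C@@H](O)c1cc(O)oc1O | intermediate (not isolated)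
13 | (2E,5R)-5-[(3S)-2,5-dioxooxolan-3-yl]-5-hydroxy-2-[(3E,7E)-4,8,12-trimethyltrideca-3,7,11-trien-1-yl]pent-2-enal | CC(C)=CCC/C(C)=C/CC/C(C)=C/CC/C(C=O)=C\C[C@@H](O)[C@@H]1CC(=O)OC1=O | target

## Step count and risks

Total step count: 5. Longest linear sequence: 5 steps (1/2 → 4 → 6 → 7 → 9 → 13).

**Most likely to fail, in order:**

**Step 5.** The risks are ene oxidation of the chain alkenes, stalling at 11, the wrong or an epimerised ring stereocentre, and base-induced acyl transfer of the free OH onto the anhydride (paraconic lactone or oligomers). The fallback sets out from 9 and returns at 13, and replaces the hydrogen-bond-directed in-flask prototropy by a covalently tethered, stepwise protonation. The photooxygenation is run under the established hindered-base conditions (O2, hν, 5,10,15,20-tetraphenylporphyrin, iPr2NEt, CH2Cl2, −78 °C) and hydroxybutenolide 11 is isolated. Its carbinol OH and lactol OH are bridged with tBu2Si(OTf)2 and 2,6-lutidine to give the di-tert-butylsilylene acetal F1, which has no free OH and cannot ring-open. Soft enolisation with Me3SiOTf and Et3N at −78 °C gives the tethered 2-(trimethylsilyloxy)furan F2. HF·pyridine in THF at −78 °C then removes the trimethylsilyl group and protonates the two ring carbons while the siladioxane ring still holds the carbinol oxygen and the enol oxygen syn-periplanar, so the proton enters anti to the side chain, in the same sense as the main route. The tether leaves as the difluorosilane and 13 is obtained.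

**Step 4.** The risks are the level and sense of enantioselection with a heteroaromatic aldehyde and a large α-substituent on the dienol ether. The fallback sets out from 8 and 4 and returns at 9; it sets the carbinol by reagent-controlled allylboration and makes the enal by olefin cross-metathesis. Aldehyde 8 is allylated with (+)-B-allyldiisopinocampheylborane (Et2O, −78 °C; NaOH, H2O2) to (R)-1-(furan-3-yl)but-3-en-1-ol F3. Ketone 4 is methylenated with Ph3P=CH2 to the methylene acetal F4, which is hydrolysed with aqueous oxalic acid to the 2-methylidene aldehyde F5. Cross-metathesis of F3 with F5 using the second-generation Hoveyda–Grubbs catalyst, [1,3-bis(2,4,6-trimethylphenyl)imidazolidin-2-ylidene]dichloro[(2-isopropoxyphenyl)methylidene]ruthenium, in CH2Cl2 at 40 °C gives the E-enal 9 directly.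

**Step 1.** The risks are dialkylation and proton exchange of the keto-acetal enolate. The fallback sets out from 2 and returns at 6, bypassing steps 1 and 2 with an sp3–sp2 cross-coupling. Bromide 2 is homologated with bis(pinacolatoboryl)methane and NaOtBu in THF (deborylative alkylation) to the homofarnesyl pinacol boronate F6. Crotonaldehyde is α-iodinated (I2, K2CO3, catalytic 4-(dimethylamino)pyridine, THF/H2O) to (2Z)-2-iodobut-2-enal F7. B-alkyl Suzuki–Miyaura coupling of F6 with F7 ([1,1'-bis(diphenylphosphino)ferrocene]dichloropalladium, PdCl2(dppf), Cs2CO3, DMF/H2O, 50 °C) proceeds with retention of the alkene geometry and gives 6.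

## Further compounds

F1 | step 5 | di-tert-butylsilylene acetal of 11 (silicon bridging the carbinol oxygen and the lactol oxygen) | CC(C)=CCC/C(C)=C/CC/C(C)=C/CC/C(C=O)=C\C[C@H]1O[Si](C(C)(C)C)(C(C)(C)C)OC2OC(=O)C=C12
F2 | step 5 | tethered 2-(trimethylsilyloxy)furan (2,5-bis(silyloxy)furan with the di-tert-butylsilylene bridge to the carbinol oxygen) | CC(C)=CCC/C(C)=C/CC/C(C)=C/CC/C(C=O)=C\C[C@H]1O[Si](C(C)(C)C)(C(C)(C)C)Oc2oc(O[Si](C)(C)C)cc12
F3 | step 4 | (R)-1-(furan-3-yl)but-3-en-1-ol | C=CC[C@@H](O)c1ccoc1
F4 | step 4 | (5E,9E)-2-(dimethoxymethyl)-6,10,14-trimethylpentadeca-1,5,9,13-tetraene | COC(OC)C(=C)CC/C=C(\C)CC/C=C(\C)CCC=C(C)C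
F5 | step 4 | (5E,9E)-6,10,14-trimethyl-2-methylidenepentadeca-5,9,13-trienal | C=C(C=O)CC/C=C(\C)CC/C=C(\C)CCC=C(C)C
F6 | step 1 | 4,4,5,5-tetramethyl-2-[(3E,7E)-4,8,12-trimethyltrideca-3,7,11-trien-1-yl]-1,3,2-dioxaborolane | CC(C)=CCC/C(C)=C/CC/C(C)=C/CCB1OC(C)(C)C(C)(C)O1
F7 | step 1 | (2Z)-2-iodobut-2-enal | C/C=C(/C=O)I
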